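The cyclohexene ring (C1–C6; C1 bears C7, numbering as in the target) is cut at C1–C6 and C2–C3. Its cis oxygens on C3 and C6 are the ends of the four-carbon unit C3–C4–C5–C6, which is an E,E-1,4-diacetoxybutadiene, while C1, C2 and C7 are 2-bromoacrolein. One catalytic enantioselective Diels–Alder reaction therefore closes the carbocycle and fixes C3 and C6; C1 is a relay centre lost with HBr. The C4=C5 alkene left by the diene is epoxidised anti to the acetates and opened at C5 by the C6 ester, which sets the trans C4/C5 diol; tin-directed benzoylation of O5 and O7 completes the target.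

Key step: step 2

Convention: target numbering throughout; α is the face of O3 and O6, β the opposite face.

Assumption: an acyclic E,E-diene without inside substituents should add through the endo (formyl under the diene) transition state, so adduct 5 is drawn with formyl cis to both acetoxy groups, and the (R)-catalyst is the antipode that the formyl C–H···O binding model predicts for the target's C3/C6 configuration; if the exo adduct prevailed, the (S)-catalyst would give that same C3/C6 configuration.

Step 1
Reactants: 1 acrolein
Product: 3 2-bromoacrolein, via 2,3-dibromopropanal 2 (not isolated)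
Conditions: Br2, CH2Cl2, −78 °C; then Et3N, −78 → 0 °C
Reagents that add atoms: bromine, BrBr
Why: Bromination–dehydrobromination, in which electrophilic addition of bromine to the alkene is followed by amine-mediated E2 loss of HBr through the acidic α-hydrogen to give the 2-halo enal, which has no stereocentre.

Step 2
Reactants: 3 2-bromoacrolein; 4 (1E,3E)-buta-1,3-diene-1,4-diyl diacetate
Product: 5 endo adduct 1β-bromo-1α-formylcyclohex-4-ene-3α,6α-diyl diacetate
Conditions: (3aR)-1-(2-methylphenyl)-3,3-diphenyltetrahydro-1H,3H-pyrrolo[1,2-c][1,3,2]oxazaborole (20 mol%), HN(SO2CF3)2 (20 mol%), CH2Cl2, −78 → −40 °C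
Reagents that add atoms: none
Why: The N-protonated oxazaborolidine binds the formyl oxygen of s-trans 3 (with a formyl C–H···O contact to the ring oxygen) and lowers its LUMO, and the s-cis diene 4 then adds suprafacially on both partners in a concerted, asynchronous [4+2] cycloaddition that forms C2–C3 and C1–C6. The closest known reaction type is the oxazaborolidinium-catalysed enantioselective Diels–Alder addition of 2-bromoacrolein to acyclic and oxygenated dienes. The single ring (C1–C6) is closed by this intermolecular [4+2] cycloaddition, both sigma bonds in one step. C3 and C6 are cis because both acetoxy groups are outside substituents of the E,E-diene, C1 follows from the endo transition state, and the absolute sense of all three comes from the catalyst aryl group shielding one face of the bound enal so that the diene should add to the Si face of the bromine-bearing carbon. The step needs facial and endo/exo selectivity together, because the exo adduct formed on the same enal face has the opposite C3/C6 configuration and would feed the enantiomeric series once C1 is erased; the minor diastereomer is therefore removed by chromatography at this stage, and regiochemistry is not an issue since the diene termini are equivalent.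

Step 3
Reactants: 5 endo adduct
Product: 6 1β-bromo-1α-formyl-4β,5β-epoxycyclohexane-3α,6α-diyl diacetate
Conditions: dimethyldioxirane (acetone solution), CH2Cl2, 0 °C → rt
Reagents that add atoms: dimethyldioxirane, CC1(C)OO1
Why: Dioxirane epoxidation, a concerted electrophilic oxygen transfer that should be faster at the alkene than at the electron-poor α-bromo aldehyde C–H, delivered to the β face opposite both allylic acetoxy groups (half-chair with bromine equatorial leaves that face open), which sets the C4 and C5 oxygens β.

Step 4
Reactants: 6 epoxy bromo aldehyde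
Product: 7 3α,6α-diacetoxy-4β,5β-epoxycyclohex-1-ene-1-carbaldehyde
Conditions: DBU (1.05 equiv), CH2Cl2, −20 → 0 °C
Reagents that add atoms: none
Why: E2 dehydrobromination, which can only run toward C2 because the β-bromine on C1 is antiperiplanar to the α-hydrogen of C2 whereas H6 lies on the same face as bromine, so the C1=C2 enal forms and the relay centre C1 disappears.

Step 5
Reactants: 7 epoxy enal diacetate
Product: 8 1-(hydroxymethyl)-4β,5β-epoxycyclohex-1-ene-3α,6α-diol
Conditions: i-Bu2AlH (6.5 equiv), CH2Cl2, −78 °C; aq. potassium sodium tartrate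
Reagents that add atoms: none
Why: Aluminium hydride reduction, giving 1,2-reduction of the enal and reductive cleavage of both acetates at a temperature at which the epoxide is not attacked, with no stereocentre touched.

Step 6
Reactants: 8 epoxy triol
Product: 11 3-O-TBS ether of 8, via boronate 9 (not isolated), via silylated boronate 10 (not isolated)
Conditions: PhB(OH)2, MgSO4, MeCN, rt; then TBSOTf, 2,6-lutidine, CH2Cl2, −20 → 0 °C; then pinacol, rt
Reagents that add atoms: tert-butyldimethylsilyl trifluoromethanesulfonate, CC(C)(C)[Si](C)(C)OS(=O)(=O)C(F)(F)F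
Why: Transient boronic ester protection, in which phenylboronic acid ties up only the 1,3-related O6/O7 pair as a six-membered boronate, O3–H is then the sole hydroxyl available for silylation, and transesterification with pinacol frees the diol without touching a stereocentre.

Step 7
Reactants: 11 3-O-TBS epoxy diol
Product: 12 6,7-di-O-acetate of 11
Conditions: Ac2O, pyridine, DMAP (cat.), CH2Cl2, 0 °C → rt
Reagents that add atoms: acetic anhydride, CC(=O)OC(C)=O
Why: Nucleophile-catalysed O-acylation of both free hydroxyls, which places the participating ester on O6 while the silyl ether on O3 cannot participate.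

Step 8
Reactants: 12 epoxy diacetate
Product: 16 3-O-TBS tetrol, via acetoxonium ion 13 (not isolated), via 6-O-acetate 14 (not isolated), via 5-O-acetate 15 (not isolated)
Conditions: BF3·OEt2, CH2Cl2, −40 → 0 °C; aq. NaHCO3; then K2CO3 (cat.), MeOH, 0 °C
Reagents that add atoms: none
Why: Lewis acid-promoted epoxide opening with neighbouring-group participation, in which the carbonyl oxygen of the C6 acetate attacks C5 from the α face in a 5-exo SN2 displacement (inversion at C5 makes O5 α and cis to O6, O4 stays β), and since hydrolysis of the dioxolanylium ion would be expected to leave the ester on the pseudoaxial O6 rather than O5, both hydroxy acetates are converged by methanolysis to one tetrol.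

Step 9
Reactants: 16 3-O-TBS tetrol; 17 benzoyl chloride
Product: 19 3-O-TBS ether of the target, via stannylene acetal 18 (not isolated)
Conditions: Bu2SnO (1.1 equiv), MeOH, reflux, evaporate; then BzCl (2.1 equiv), Et3N (1.1 equiv), THF, 0 °C
Reagents that add atoms: benzoyl chloride, O=C(Cl)c1ccccc1
Why: Stannylene acetal-directed acylation, in which the tin acetal should form on the cis O5/O6 pair and activate the equatorial O5 while the primary O7 takes the second benzoyl group, leaving the pseudoaxial, doubly flanked O6–H and the O4–H next to the silyl ether free, as in the 3,6-di-O-benzoylation of galactopyranosides.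

Step 10
Reactants: 19 3-O-TBS ether of the target
Product: 20 [(3S,4R,5R,6R)-5-(benzoyloxy)-3,4,6-trihydroxycyclohex-1-en-1-yl]methyl benzoate
Conditions: HF·pyridine, THF–pyridine, 0 °C → rt
Reagents that add atoms: none
Why: Fluoride-mediated desilylation under mildly acidic conditions, which should remove the silyl ether without benzoyl migration or ester cleavage.

Compound list
1 | acrolein (prop-2-enal) | C=CC=O | starting material
2 | 2,3-dibromopropanal (racemic, not isolated) | O=CC(Br)CBr | intermediate
3 | 2-bromoacrolein | C=C(Br)C=O | intermediate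
4 | (1E,3E)-buta-1,3-diene-1,4-diyl diacetate | CC(=O)O/C=C/C=C/OC(C)=O | starting material
5 | 1β-bromo-1α-formylcyclohex-4-ene-3α,6α-diyl diacetate (endo adduct, formyl cis to both acetoxy groups) | O=C[C@]1(Br)C[C@H](OC(C)=O)C=C[C@@H]1OC(C)=O | intermediate
6 | 1β-bromo-1α-formyl-4β,5β-epoxycyclohexane-3α,6α-diyl diacetate (epoxide anti to the acetates) | O=C[C@]1(Br)C[C@H](OC(C)=O)[C@H]2O[C@H]2[C@@H]1OC(C)=O | intermediate
7 | 3α,6α-diacetoxy-4β,5β-epoxycyclohex-1-ene-1-carbaldehyde | O=CC1=C[C@H](OC(C)=O)[C@H]2O[C@H]2[C@@H]1OC(C)=O | intermediate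
8 | 1-(hydroxymethyl)-4β,5β-epoxycyclohex-1-ene-3α,6α-diol | OCC1=C[C@H](O)[C@H]2O[C@H]2[C@@H]1O | intermediate
9 | 6,7-O-phenylboronate of 8, O3–H free (not isolated) | c1ccccc1B3OCC2=C[C@H](O)[C@H]4O[C@H]4[C@@H]2O3 | intermediate
10 | 3-O-tert-butyldimethylsilyl ether of 9 (not isolated) | c1ccccc1B3OCC2=C[C@H](O[Si](C)(C)C(C)(C)C)[C@H]4O[C@H]4[C@@H]2O3 | intermediate
11 | 3-O-tert-butyldimethylsilyl ether of 8, O6–H and O7–H free | OCC1=C[C@H](O[Si](C)(C)C(C)(C)C)[C@H]2O[C@H]2[C@@H]1O | intermediate
12 | 6,7-di-O-acetate of 11 | CC(=O)OCC1=C[C@H](O[Si](C)(C)C(C)(C)C)[C@H]2O[C@H]2[C@@H]1OC(C)=O | intermediate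
13 | 5α,6α-fused 2-methyl-1,3-dioxolan-2-ylium ion with O4β bound to BF3, zwitterion (not isolated) | CC(=O)OCC1=C[C@H](O[Si](C)(C)C(C)(C)C)[C@@H](O[B-](F)(F)F)[C@@H]2OC(C)=[O+][C@H]12 | intermediate
14 | 3-O-TBS 6,7-di-O-acetate with 4β-OH and 5α-OH free (not isolated) | CC(=O)OCC1=C[C@H](O[Si](C)(C)C(C)(C)C)[C@@H](O)[C@H](O)[C@@H]1OC(C)=O | intermediate
15 | 3-O-TBS 5,7-di-O-acetate with 4β-OH and 6α-OH free (not isolated) | CC(=O)OCC1=C[C@H](O[Si](C)(C)C(C)(C)C)[C@@H](O)[C@H](OC(C)=O)[C@@H]1O | intermediate
16 | 1-(hydroxymethyl)-3α-(tert-butyldimethylsilyloxy)cyclohex-1-ene-4β,5α,6α-triol | OCC1=C[C@H](O[Si](C)(C)C(C)(C)C)[C@@H](O)[C@H](O)[C@@H]1O | intermediate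
17 | benzoyl chloride | O=C(Cl)c1ccccc1 | starting material
18 | 5,6-O-dibutylstannylene acetal of 16 (not isolated) | OCC1=C[C@H](O[Si](C)(C)C(C)(C)C)[C@@H](O)[C@@H]2O[Sn](CCCC)(CCCC)O[C@H]12 | intermediate
19 | 3-O-tert-butyldimethylsilyl ether of the target (5α-OBz, 7-OBz, 4β-OH, 6α-OH) | O=C(OCC1=C[C@H](O[Si](C)(C)C(C)(C)C)[C@@H](O)[C@H](OC(=O)c2ccccc2)[C@@H]1O)c1ccccc1 | intermediate
20 | [(3S,4R,5R,6R)-5-(benzoyloxy)-3,4,6-trihydroxycyclohex-1-en-1-yl]methyl benzoate | O=C(OCC1=C[C@H](O)[C@@H](O)[C@H](OC(=O)c2ccccc2)[C@@H]1O)c1ccccc1 | target

Total step count: 10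
Longest linear sequence: 10 steps (1 → 20); 4 and 17 are purchased.

Steps most likely to fail

Step 2. The diacyloxydiene may add too slowly to the catalyst-bound enal (ester carbonyls competing for boron, polymerisation of 3), or facial or endo/exo control may be poor, which would erode enantiopurity once C1 is erased. Fallback: setting out from 3 and 4, uncatalysed heating (toluene, 70 °C, BHT) should give the racemic endo adduct, that is 5 together with its enantiomer F1. Condensation of the pair with (1R,2R)-N,N'-dimethyl-1,2-diphenylethane-1,2-diamine (MgSO4, CH2Cl2) gives two diastereomers, the imidazolidine of 5 F2 and the imidazolidine of the enantiomer F3, which are separated by chromatography. Hydrolysis of F2 (aq. citric acid, THF) releases 5, where the route is rejoined.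

Step 3. The oxidant may convert the formyl C–H into the acid, or oxygen transfer to the doubly deactivated alkene may be too slow. Fallback: setting out from 5, NaBH4 (EtOH–THF, −20 °C) reduces the aldehyde to the bromo alcohol F4. m-CPBA (NaHCO3, ClCH2CH2Cl, 40 °C) then epoxidises the alkene anti to the acetates to give the epoxy bromo alcohol F5. Dess–Martin periodinane (NaHCO3, CH2Cl2) restores the aldehyde, and the route is rejoined at 6.

Step 8. The Lewis acid may cause loss of the silyl ether, ionisation at the allylic C6–O or C7–O bonds, or hydride-shift rearrangement of the epoxide faster than ester participation. Fallback: setting out from 11 (step 7 is skipped), Cs2CO3 under CO2 (1 atm) in DMF converts O6–H into its carbonate anion, which opens the epoxide at C5 in the same 5-exo, invertive sense to give the 5,6-cyclic carbonate F6. K2CO3 in MeOH then cleaves the carbonate, and the route is rejoined at 16.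

Further compounds
F1 | step 2 | enantiomer of 5 (formed with 5 as the racemate) | O=C[C@@]1(Br)C[C@@H](OC(C)=O)C=C[C@H]1OC(C)=O
F2 | step 2 | imidazolidine of 5 with (1R,2R)-N,N'-dimethyl-1,2-diphenylethane-1,2-diamine | CN1[C@H](c2ccccc2)[C@@H](c2ccccc2)N(C)C1[C@]1(Br)C[C@H](OC(C)=O)C=C[C@@H]1OC(C)=O
F3 | step 2 | imidazolidine of F1 with the same diamine | CN1[C@H](c2ccccc2)[C@@H](c2ccccc2)N(C)C1[C@@]1(Br)C[C@@H](OC(C)=O)C=C[C@H]1OC(C)=O
F4 | step 3 | 1β-bromo-1α-(hydroxymethyl)cyclohex-4-ene-3α,6α-diyl diacetate | OC[C@]1(Br)C[C@H](OC(C)=O)C=C[C@@H]1OC(C)=O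
F5 | step 3 | 1β-bromo-1α-(hydroxymethyl)-4β,5β-epoxycyclohexane-3α,6α-diyl diacetate | OC[C@]1(Br)C[C@H](OC(C)=O)[C@H]2O[C@H]2[C@@H]1OC(C)=O
F6 | step 8 | 5α,6α-cyclic carbonate of 16 (3-O-TBS, 4β-OH and 7-OH free) | OCC1=C[C@H](O[Si](C)(C)C(C)(C)C)[C@@H](O)[C@@H]2OC(=O)O[C@H]12
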